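**Retrosynthetic overview**
- The plan rests on ring A (C10=C1–C2–C3–C4–C5). Without the C2 carbonyl it is a cyclohexene whose C4 bears CH3 and a carbonyl carbon, with H5 cis to that carbonyl. That is the exo [4+2] adduct of methacrolein (C3=C4) and the semicyclic diene C2=C1–C10=C5 attached to ring B (C5–C10).
- End game, read backwards: C15–OH comes from its TBS ether, C2=O from allylic oxidation of C2H2, and CO2Me from the C4 formyl group.
- The diene comes from the C10 ketone of ring B by enol triflate formation and vinyl Stille coupling.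
- Ring B is bought as 2-methylcyclohexenone. C8 is set by copper-catalysed asymmetric methyl addition. Quaternary C9 is set by enolate alkylation with an E allylic iodide made from a butynyl ether. C13 is set by Ru-binap hydrogenation of the resulting homoallylic alcohol.
- Ring order: ring B is present from the start; ring A is closed last, in the cycloaddition.

Key step: step 9

Numbering: halimane numbering. Ring A is C1–C5 and C10; ring B is C5–C10. C4 bears CH3 and the carbonyl carbon. C8 and C9 each bear CH3. C9 bears the chain C11–C15, with CH3 on C13.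

Assumption: the ligand and catalyst antipodes named in steps 3, 5 and 9 are those predicted by the accepted models for the nearest known substrates; if a check of the first product shows the opposite sense, the mirror-image ligand, equally available, is used.

**Step 1**
Reactants: 1 tert-butyl(but-3-yn-1-yloxy)dimethylsilane; 2 trimethylaluminium
Product: 5 (E)-5-(tert-butyldimethylsilyloxy)-3-methylpent-2-en-1-ol, via alkenyldimethylalane 3 (not isolated), via lithium alkenylalanate 4 (not isolated)
Conditions: Me3Al (2 equiv), Cp2ZrCl2 (25 mol %), CH2Cl2, 0 °C to rt; evaporate; n-BuLi, hexane–THF, −78 to 0 °C; (CH2O)n, rt; aqueous work-up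
Reagents that add atoms: paraformaldehyde, reacting as formaldehyde, C=O
Why: Zirconium-catalysed syn carboalumination of the terminal alkyne (Negishi carboalumination) puts CH3 on the internal carbon and aluminium on the terminus, and the derived alanate adds to formaldehyde with retention, so only the E trisubstituted allylic alcohol is expected.

**Step 2**
Reactants: 5 (E)-5-(tert-butyldimethylsilyloxy)-3-methylpent-2-en-1-ol
Product: 6 (E)-tert-butyl[(5-iodo-3-methylpent-3-en-1-yl)oxy]dimethylsilane
Conditions: PPh3, imidazole, I2, CH2Cl2, 0 °C, dark; used at once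
Reagents that add atoms: iodine, [I][I]
Why: Appel-type iodination displaces the oxyphosphonium group of the primary allylic alcohol by SN2 and leaves the alkene geometry and the silyl ether untouched.

**Step 3**
Reactants: 7 2-methylcyclohex-2-en-1-one; 2 trimethylaluminium
Product: 9 (R)-[(2,3-dimethylcyclohex-1-en-1-yl)oxy]trimethylsilane, via dimethylaluminium enolate 8 (not isolated)
Conditions: Cu(OTf)2 (2 mol %), (R)-binaphthol phosphoramidite of bis[(S)-1-phenylethyl]amine (4 mol %), Me3Al (1.4 equiv), Et2O, −30 °C; then TMSOTf, −30 to 0 °C; Et3N, cold aq NaHCO3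
Reagents that add atoms: trimethylsilyl triflate, C[Si](C)(C)OS(=O)(=O)C(F)(F)F
Why: Copper-catalysed asymmetric conjugate addition of an aluminium alkyl sets C8 because the chiral phosphoramidite–copper complex selects the enone face, and O-silylation of the poorly nucleophilic aluminium enolate stores the tetrasubstituted enolate regiospecifically for the next step.

**Step 4**
Reactants: 9 (R)-[(2,3-dimethylcyclohex-1-en-1-yl)oxy]trimethylsilane; 6 (E)-tert-butyl[(5-iodo-3-methylpent-3-en-1-yl)oxy]dimethylsilane
Product: 12 (2S,3R)-2-[(E)-5-hydroxy-3-methylpent-2-en-1-yl]-2,3-dimethylcyclohexan-1-one, via lithium enolate 10 (not isolated), via silyl ether ketone 11 (not isolated)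
Conditions: MeLi (1.05 equiv), THF, 0 °C to rt; DMPU; 6, −78 to −20 °C; then 2 M aq HCl, MeOH, rt
Reagents that add atoms: none
Why: Regiospecific release of the lithium enolate from the silyl enol ether and SN2 alkylation with a reactive allylic iodide build quaternary C9; the C8 methyl lies pseudoaxial in the enolate half-chair to avoid the C9 methyl, so the iodide enters from the opposite face (chain trans to the C8 methyl, the two methyls cis), and the acid quench frees the hydroxyl needed in step 5.

**Step 5**
Reactants: 12 (2S,3R)-2-[(E)-5-hydroxy-3-methylpent-2-en-1-yl]-2,3-dimethylcyclohexan-1-one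
Product: 13 (2S,3R)-2-[(3R)-5-hydroxy-3-methylpentyl]-2,3-dimethylcyclohexan-1-one
Conditions: Ru(OAc)2[(R)-binap] (1–2 mol %), H2 (100 bar), MeOH, 25 °C
Reagents that add atoms: none
Why: In this hydroxyl-directed asymmetric hydrogenation of a homoallylic alcohol the alcohol binds ruthenium and the diphosphine decides which face of the E C12=C13 alkene receives hydrogen, which should give 13R, while the hindered isolated ketone is not a substrate for the dicarboxylate catalyst.

**Step 6**
Reactants: 13 (2S,3R)-2-[(3R)-5-hydroxy-3-methylpentyl]-2,3-dimethylcyclohexan-1-one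
Product: 14 (2S,3R)-2-[(3R)-5-(tert-butyldimethylsilyloxy)-3-methylpentyl]-2,3-dimethylcyclohexan-1-one
Conditions: TBSCl, imidazole, CH2Cl2, rt
Reagents that add atoms: tert-butyldimethylsilyl chloride, CC(C)(C)[Si](C)(C)Cl
Why: Standard O-silylation of a primary alcohol masks C15–OH against base, Lewis acid and the oxidants that follow.

**Step 7**
Reactants: 14 (2S,3R)-2-[(3R)-5-(tert-butyldimethylsilyloxy)-3-methylpentyl]-2,3-dimethylcyclohexan-1-one
Product: 16 (5R,6S)-6-[(3R)-5-(tert-butyldimethylsilyloxy)-3-methylpentyl]-5,6-dimethylcyclohex-1-en-1-yl trifluoromethanesulfonate, via potassium enolate 15 (not isolated)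
Conditions: KN(SiMe3)2, THF, −78 °C; PhNTf2, −78 °C to rt
Reagents that add atoms: N-phenylbis(trifluoromethanesulfonimide), O=S(=O)(N(c1ccccc1)S(=O)(=O)C(F)(F)F)C(F)(F)F
Why: Enol triflate formation is regiochemically unambiguous because C9 is quaternary, so enolisation can only run toward C5 and O-sulfonylation fixes the C5=C10 alkene.

**Step 8**
Reactants: 16 the C10 enol triflate; 17 tributyl(vinyl)stannane
Product: 18 tert-butyl({(3R)-5-[(1S,6R)-2-ethenyl-1,6-dimethylcyclohex-2-en-1-yl]-3-methylpentyl}oxy)dimethylsilane (ring B diene C2=C1–C10=C5)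
Conditions: Pd(PPh3)4 (5 mol %), LiCl (3 equiv), THF, reflux
Reagents that add atoms: none
Why: Stille coupling of an enol triflate with a vinylstannane, chloride-assisted, joins C10 to C1 under neutral conditions that leave the silyl ether and all three stereocentres alone.

**Step 9**
Reactants: 18 ring B diene; 19 methacrolein
Product: 20 (4S,5S,8R,9S,13R)-15-(tert-butyldimethylsilyloxy)halim-1(10)-ene bearing CHO on C4 (CHO cis to H5, C4 methyl trans to H5)
Conditions: (S)-oxazaborolidinium triflimide (20 mol %; from (S)-α,α-diphenylprolinol and o-tolylboronic acid, then slightly less than 1 equiv HN(SO2CF3)2 per boron), 19 (5 equiv), CH2Cl2, −78 to −40 °C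
Reagents that add atoms: none
Why: The boron-bound s-trans enal and the s-cis diene combine in a concerted, asynchronous [4+2] cycloaddition in which C2–C3 runs ahead of C4–C5; the closest known reaction type is the oxazaborolidinium-catalysed, exo-selective Diels–Alder reaction of 2-methylacrolein with cyclic and semicyclic dienes. Ring A (C10, C1, C2, C3, C4, C5) closes as a six-membered carbocycle by intermolecular cycloaddition across the diene termini C2 and C5, which leaves the alkene at C1=C10. The unhindered vinyl terminus C2 carries the larger HOMO coefficient and attacks the enal β-carbon C3, so quaternary C4 ends on C5, and quaternary C9 helps by destabilising the s-trans rotamer, in which C2H2 would press on the C9 substituents. C4 is set by the catalyst: B–O coordination and a formyl C–H···O contact hold the enal over one phenyl group of the (S)-prolinol-derived ring, so only the Re face of C4 is open. C5 is set by the exo mode (methyl under the diene, formyl pointing away, hence CHO cis to H5), preferred because an endo formyl group would push the bulky boron complex under ring B and against C9; with enal face, regiochemistry and exo mode fixed, the diene has to react on the face that bears the C8 and C9 methyl groups, anti to the C9 chain. The step thus needs regio-, exo- and diene-face selectivity, and the last rests on the reagent, since ring B can flip between two half-chairs and offers only a small bias of its own, which may oppose the catalyst.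

**Step 10**
Reactants: 20 the C4 aldehyde
Product: 21 (4S,5S,8R,9S,13R)-15-(tert-butyldimethylsilyloxy)halim-1(10)-ene bearing CO2H on C4
Conditions: NaClO2, NaH2PO4, 2-methylbut-2-ene (large excess), t-BuOH–H2O, 0 °C to rt
Reagents that add atoms: sodium chlorite, [Na+].[O-]Cl=O
Why: Pinnick oxidation converts even a neopentyl-type aldehyde to the acid under mildly acidic conditions, C4 has no hydrogen to lose, and the alkene scavenger protects C1=C10 from hypochlorous acid.

**Step 11**
Reactants: 21 the C4 acid
Product: 23 methyl ester of 21 (CO2CH3 on C4), via potassium carboxylate 22 (not isolated)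
Conditions: K2CO3, MeI, DMF, rt
Reagents that add atoms: iodomethane, C[I]
Why: SN2 O-alkylation of the carboxylate forms the ester at oxygen and so avoids any attack at the crowded carbonyl carbon next to quaternary C4.

**Step 12**
Reactants: 23 the C4 methyl ester
Product: 24 (4S,5S,8R,9S,13R)-methyl 15-(tert-butyldimethylsilyloxy)-2-oxohalim-1(10)-en-oate (C2=O conjugated with C1=C10)
Conditions: CrO3, 3,5-dimethylpyrazole (15 equiv each), CH2Cl2, −20 °C
Reagents that add atoms: chromium trioxide, O=[Cr](=O)=O
Why: Allylic oxidation with the CrO3–3,5-dimethylpyrazole complex attacks the ring methylene attached to the CH end of a trisubstituted alkene, here C2, in the way 5-ene steroids give 7-ketones, while C9 has no hydrogen and the tertiary C5–H is crowded by C4 and cannot end as a ketone.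

**Step 13**
Reactants: 24 the enone silyl ether
Product: 25 CNP0157174.1, (4S,5S,8R,9S,13R)-methyl 15-hydroxy-2-oxohalim-1(10)-en-oate
Conditions: HF·pyridine, pyridine, THF, 0 °C to rt
Reagents that add atoms: none
Why: Fluoride-driven cleavage of the primary silyl ether under weakly acidic buffering frees C15–OH without base, which matters because H5 is the γ-hydrogen of the enone and could be lost through the extended enolate.

**Compound list**
1 | tert-butyl(but-3-yn-1-yloxy)dimethylsilane | C#CCCO[Si](C)(C)C(C)(C)C | starting material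
2 | trimethylaluminium | C[Al](C)C | starting material
3 | (E)-[4-(tert-butyldimethylsilyloxy)-2-methylbut-1-en-1-yl]dimethylalane | C[Al](C)/C=C(\C)CCO[Si](C)(C)C(C)(C)C | intermediate
4 | lithium butyl[(E)-4-(tert-butyldimethylsilyloxy)-2-methylbut-1-en-1-yl]dimethylaluminate | [Li+].CCCC[Al-](C)(C)/C=C(\C)CCO[Si](C)(C)C(C)(C)C | intermediate
5 | (E)-5-(tert-butyldimethylsilyloxy)-3-methylpent-2-en-1-ol | OC/C=C(\C)CCO[Si](C)(C)C(C)(C)C | intermediate
6 | (E)-tert-butyl[(5-iodo-3-methylpent-3-en-1-yl)oxy]dimethylsilane | IC/C=C(\C)CCO[Si](C)(C)C(C)(C)C | intermediate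
7 | 2-methylcyclohex-2-en-1-one | CC1=CCCCC1=O | starting material
8 | dimethylaluminium (R)-2,3-dimethylcyclohex-1-en-1-olate | C[Al](C)OC1=C(C)[C@H](C)CCC1 | intermediate
9 | (R)-[(2,3-dimethylcyclohex-1-en-1-yl)oxy]trimethylsilane | C[Si](C)(C)OC1=C(C)[C@H](C)CCC1 | intermediate
10 | lithium (R)-2,3-dimethylcyclohex-1-en-1-olate | [Li+].[O-]C1=C(C)[C@H](C)CCC1 | intermediate
11 | (2S,3R)-2-[(E)-5-(tert-butyldimethylsilyloxy)-3-methylpent-2-en-1-yl]-2,3-dimethylcyclohexan-1-one | O=C1CCC[C@@H](C)[C@]1(C)C/C=C(\C)CCO[Si](C)(C)C(C)(C)C | intermediate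
12 | (2S,3R)-2-[(E)-5-hydroxy-3-methylpent-2-en-1-yl]-2,3-dimethylcyclohexan-1-one | O=C1CCC[C@@H](C)[C@]1(C)C/C=C(\C)CCO | intermediate
13 | (2S,3R)-2-[(3R)-5-hydroxy-3-methylpentyl]-2,3-dimethylcyclohexan-1-one | O=C1CCC[C@@H](C)[C@]1(C)CC[C@@H](C)CCO | intermediate
14 | (2S,3R)-2-[(3R)-5-(tert-butyldimethylsilyloxy)-3-methylpentyl]-2,3-dimethylcyclohexan-1-one | O=C1CCC[C@@H](C)[C@]1(C)CC[C@@H](C)CCO[Si](C)(C)C(C)(C)C | intermediate
15 | potassium enolate of 14 (C10–O, C5=C10) | [K+].[O-]C1=CCC[C@@H](C)[C@]1(C)CC[C@@H](C)CCO[Si](C)(C)C(C)(C)C | intermediate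
16 | (5R,6S)-6-[(3R)-5-(tert-butyldimethylsilyloxy)-3-methylpentyl]-5,6-dimethylcyclohex-1-en-1-yl trifluoromethanesulfonate | O=S(=O)(OC1=CCC[C@@H](C)[C@]1(C)CC[C@@H](C)CCO[Si](C)(C)C(C)(C)C)C(F)(F)F | intermediate
17 | tributyl(vinyl)stannane | C=C[Sn](CCCC)(CCCC)CCCC | starting material
18 | tert-butyl({(3R)-5-[(1S,6R)-2-ethenyl-1,6-dimethylcyclohex-2-en-1-yl]-3-methylpentyl}oxy)dimethylsilane | C=CC1=CCC[C@@H](C)[C@]1(C)CC[C@@H](C)CCO[Si](C)(C)C(C)(C)C | intermediate
19 | methacrolein | CC(=C)C=O | starting material
20 | (4S,5S,8R,9S,13R)-15-(tert-butyldimethylsilyloxy)halim-1(10)-ene with CHO on C4 | O=C[C@@]1(C)CCC=C2[C@@H]1CC[C@@H](C)[C@]2(C)CC[C@@H](C)CCO[Si](C)(C)C(C)(C)C | intermediate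
21 | corresponding C4 carboxylic acid | OC(=O)[C@@]1(C)CCC=C2[C@@H]1CC[C@@H](C)[C@]2(C)CC[C@@H](C)CCO[Si](C)(C)C(C)(C)C | intermediate
22 | potassium carboxylate of 21 | [K+].[O-]C(=O)[C@@]1(C)CCC=C2[C@@H]1CC[C@@H](C)[C@]2(C)CC[C@@H](C)CCO[Si](C)(C)C(C)(C)C | intermediate
23 | corresponding C4 methyl ester | COC(=O)[C@@]1(C)CCC=C2[C@@H]1CC[C@@H](C)[C@]2(C)CC[C@@H](C)CCO[Si](C)(C)C(C)(C)C | intermediate
24 | 2-oxo-1(10)-ene methyl ester, C15 TBS ether | COC(=O)[C@@]1(C)CC(=O)C=C2[C@@H]1CC[C@@H](C)[C@]2(C)CC[C@@H](C)CCO[Si](C)(C)C(C)(C)C | intermediate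
25 | CNP0157174.1 | COC(=O)[C@@]1(C)CC(=O)C=C2[C@@H]1CC[C@@H](C)[C@]2(C)CC[C@@H](C)CCO | target

**Totals and risks**

Total step count: 13. Longest linear sequence: 12 (steps 1, 2 and 4 to 13).

**Step 9.** The approach syn to the C8 and C9 methyl groups is the more crowded one. The diene may therefore meet the open enal face through its other face in the endo mode, which is a loss of diene-face and exo selectivity. C4 would still be set by the catalyst, but C5 would be inverted. The fallback sets C5 after the cycloaddition instead of in it.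
- It sets out from diene 18. The cycloaddition is run as before, and the C5-epimeric aldehyde F1, alone or mixed with 20, is taken through the operations of steps 10 to 12.
- These give the C5-epimeric acid F2, its potassium carboxylate F3, the C5-epimeric methyl ester F4 and the C5-epimeric enone F5.
- In F5 the C5 hydrogen is the γ-hydrogen of the enone. DBU in toluene (or NaOMe in MeOH) removes and returns it reversibly, while quaternary C4 cannot change.
- Enone 24 is separated and F5 is resubmitted; the route is rejoined at 24.
- The position of this equilibrium is not known in advance and may lie toward F5, so recycling is part of the plan. For the same reason, base is avoided after step 12 in the main route.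

**Step 5.** The hydroxyl arm sits on the fully substituted alkene carbon, a pattern less tested than the classical homoallylic case. Slow reduction, weak face selection or alkene migration before reduction are therefore possible. The fallback gives up hydroxyl direction altogether.
- Step 4 is quenched with aqueous NH4Cl so that silyl ether ketone 11 is isolated.
- 11 is hydrogenated with a cationic iridium complex [Ir(cod)(L)][B(C6H3-3,5-(CF3)2)4] (L = chiral bicyclic pyridine–phosphinite), H2 (50 bar), CH2Cl2, rt.
- This catalyst class reduces E alkenes of the CH2–CH=C(CH3)–CH2 type by shape recognition alone.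
- It gives 14 directly. The route is rejoined at 14, and steps 5 and 6 drop out.

**Step 12.** The chromium reagent may abstract the tertiary allylic hydrogen at C5 or stall on the hindered alkene, giving poor site selectivity or low conversion. The fallback brings in the C2 oxygen by 1,3-transposition instead of C–H oxidation.
- From ester 23, mCPBA gives the C1–C10 epoxide F6. It is drawn with oxygen anti to the C9 chain; the other epoxide converges.
- PhSeNa (from PhSeSePh and NaBH4, EtOH) opens it at secondary C1 to the hydroxy selenide F7.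
- H2O2 gives the selenoxide F8, which eliminates toward C2 to the tertiary allylic alcohol F9 (C10–OH, C1=C2).
- Pyridinium chlorochromate, C5H5NH[CrO3Cl], in CH2Cl2 effects the oxidative allylic transposition (Babler–Dauben) to enone 24, where the route is rejoined.

**Further compounds**
F1 | step 9 | (4S,5R,8R,9S,13R) aldehyde, C5 epimer of 20 | O=C[C@@]1(C)CCC=C2[C@H]1CC[C@@H](C)[C@]2(C)CC[C@@H](C)CCO[Si](C)(C)C(C)(C)C
F2 | step 9 | C5 epimer of acid 21 | OC(=O)[C@@]1(C)CCC=C2[C@H]1CC[C@@H](C)[C@]2(C)CC[C@@H](C)CCO[Si](C)(C)C(C)(C)C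
F3 | step 9 | potassium carboxylate of F2 | [K+].[O-]C(=O)[C@@]1(C)CCC=C2[C@H]1CC[C@@H](C)[C@]2(C)CC[C@@H](C)CCO[Si](C)(C)C(C)(C)C
F4 | step 9 | C5 epimer of methyl ester 23 | COC(=O)[C@@]1(C)CCC=C2[C@H]1CC[C@@H](C)[C@]2(C)CC[C@@H](C)CCO[Si](C)(C)C(C)(C)C
F5 | step 9 | C5 epimer of enone 24 | COC(=O)[C@@]1(C)CC(=O)C=C2[C@H]1CC[C@@H](C)[C@]2(C)CC[C@@H](C)CCO[Si](C)(C)C(C)(C)C
F0 | step 5 | none | none
F6 | step 12 | C1–C10 epoxide of 23, oxygen anti to the C9 chain | COC(=O)[C@@]1(C)CC[C@@H]2O[C@]23[C@@H]1CC[C@@H](C)[C@]3(C)CC[C@@H](C)CCO[Si](C)(C)C(C)(C)C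
F7 | step 12 | C10 hydroxy C1 phenylselenide (trans) | COC(=O)[C@@]1(C)CC[C@@H]([Se]c2ccccc2)[C@]3(O)[C@@H]1CC[C@@H](C)[C@]3(C)CC[C@@H](C)CCO[Si](C)(C)C(C)(C)C
F8 | step 12 | selenoxide of F7 | COC(=O)[C@@]1(C)CC[C@@H]([Se](=O)c2ccccc2)[C@]3(O)[C@@H]1CC[C@@H](C)[C@]3(C)CC[C@@H](C)CCO[Si](C)(C)C(C)(C)C
F9 | step 12 | tertiary allylic alcohol, C10–OH, C1=C2 | COC(=O)[C@@]1(C)CC=C[C@]2(O)[C@@H]1CC[C@@H](C)[C@]2(C)CC[C@@H](C)CCO[Si](C)(C)C(C)(C)C
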